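**Retrosynthetic overview**
1. Both esters go on last (angelate at C3, then methacrylate at C1) onto a trans-1,3-diol that an Evans–Tishchenko reduction delivers already differentiated; the C6 enone comes from a late allylic oxidation.
2. Seven-membered ring (formed last): C10–C11 by intramolecular reductive aldol of an isopropenyl ketone onto the cyclobutanone, then radical removal of the C10 hydroxyl.
3. Fragment union: C2–C3 by an intermolecular boron aldol of 3-methylbut-3-en-2-one with the neopentyl aldehyde on the bicyclo[3.1.1]heptenone (reagent control of C3).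
4. Cyclobutane and six-membered ring (formed first, in one step): intramolecular vinylketene–alkene [2+2] of an 8-silyloxygeranoyl chloride; the racemic ketone is resolved.
5. The acid comes from geranyl acetate by allylic oxidation at C8.

Locants: "T-locants" are those of the target chain C1(O)–C2–C3(O)–C4(Me)–C5–C6(=O)–C7=C8(Me)–C9–C10–C11(Me2)–C1, with cross-ring bonds C4–C9 and C5–C10. In the bicyclo[3.1.1]heptanes, C7 = T-C4, C6 = T-C10, C1 = T-C9, C5 = T-C5.

Assumptions: the absolute configuration of resolved ketone 11 is established by X-ray of the p-bromobenzoate of 12; (−)-Ipc2BCl is taken to give re-face addition to aldehyde 13 (Paterson's methyl-ketone model), and the (+)-reagent is used if the first run shows the opposite sense.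

**Step 1**
Reactants: 1 geranyl acetate
Product: 2 (2E,6E)-8-hydroxy-3,7-dimethylocta-2,6-dien-1-yl acetate
Conditions: SeO2 (cat.), t-BuOOH, salicylic acid (cat.), CH2Cl2, rt
Reagents that add atoms: tert-butyl hydroperoxide CC(C)(C)OO
Why: SeO2 allylic oxidation (ene then [2,3] shift) takes the electron-rich terminal alkene and gives only the (E)-hydroxymethyl isomer.

**Step 2**
Reactants: 2 hydroxy acetate
Product: 3 (2E,6E)-8-(tert-butyldiphenylsilyloxy)-3,7-dimethylocta-2,6-dien-1-yl acetate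
Conditions: TBDPSCl, imidazole, CH2Cl2, 0 °C to rt
Reagents that add atoms: tert-butyldiphenylsilyl chloride CC(C)(C)[Si](Cl)(c1ccccc1)c1ccccc1
Why: Standard silylation of a primary alcohol; TBDPS survives the later acid chloride and hot amine conditions.

**Step 3**
Reactants: 3 silyl ether acetate
Product: 4 (2E,6E)-8-(tert-butyldiphenylsilyloxy)-3,7-dimethylocta-2,6-dien-1-ol
Conditions: K2CO3, MeOH, rt
Reagents that add atoms: none
Why: Base-catalysed transesterification removes the acetate without touching the silyl ether.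

**Step 4**
Reactants: 4 allylic alcohol
Product: 5 (2E,6E)-8-(tert-butyldiphenylsilyloxy)-3,7-dimethylocta-2,6-dienal
Conditions: MnO2, CH2Cl2, rt
Reagents that add atoms: none
Why: MnO2 oxidises allylic alcohols selectively and keeps the 2E geometry.

**Step 5**
Reactants: 5 enal
Product: 6 (2E,6E)-8-(tert-butyldiphenylsilyloxy)-3,7-dimethylocta-2,6-dienoic acid
Conditions: NaClO2, NaH2PO4, 2-methyl-2-butene, t-BuOH/H2O, rt
Reagents that add atoms: sodium chlorite [Na+].[O-]Cl=O
Why: Pinnick oxidation converts the enal to the acid, with the scavenger protecting both trisubstituted alkenes from HOCl.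

**Step 6**
Reactants: 6 dienoic acid
Product: 9 rac-(1R*,5S*,7S*)-7-[(tert-butyldiphenylsilyloxy)methyl]-7-methyl-2-methylidenebicyclo[3.1.1]heptan-6-one, via acid chloride 7 (not isolated), via vinylketene 8 (not isolated)
Conditions: (COCl)2, DMF (cat.), CH2Cl2, 0 °C; evaporate; slow addition to Et3N, toluene, reflux, 0.01 M
Reagents that add atoms: none
Why: Intramolecular vinylketene–alkene [2+2] cycloaddition forms T-C10–C5 and T-C9–C4 suprafacially on the (6E)-alkene, which places the C7 methyl syn to the three-carbon bridge and CH2OSi anti; the minor endocyclic isomer that accompanies 9 (about 3:1) is compound 10 itself and is carried into step 7.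

**Step 7**
Reactants: 9 exo-methylene ketone (with co-formed 10)
Product: 10 rac-(1R*,5S*,7S*)-7-[(tert-butyldiphenylsilyloxy)methyl]-2,7-dimethylbicyclo[3.1.1]hept-2-en-6-one
Conditions: RuHCl(CO)(PPh3)3 (5 mol%), toluene, 100 °C
Reagents that add atoms: none
Why: Metal-hydride alkene isomerisation (insertion/β-hydride elimination) under neutral conditions moves the double bond into the thermodynamically favoured trisubstituted endocyclic position, as in β-pinene to α-pinene.

**Step 8**
Reactants: 10 racemic ketone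
Product: 11 (1R,5S,7S)-7-[(tert-butyldiphenylsilyloxy)methyl]-2,7-dimethylbicyclo[3.1.1]hept-2-en-6-one
Conditions: preparative chiral SFC, amylose tris(3,5-dimethylphenylcarbamate) phase, CO2/i-PrOH
Reagents that add atoms: none
Why: Resolution by chiral chromatography of a rigid, UV-active ketone gives the antipode that carries the T-C4/C5/C9 configuration of the target.

**Step 9**
Reactants: 11 resolved ketone
Product: 12 (1R,5S,7S)-7-(hydroxymethyl)-2,7-dimethylbicyclo[3.1.1]hept-2-en-6-one
Conditions: TBAF, AcOH, THF, rt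
Reagents that add atoms: none
Why: Buffered fluoride desilylation frees the primary alcohol without exposing the strained non-enolisable ketone to strong base.

**Step 10**
Reactants: 12 keto alcohol
Product: 13 (1R,5S,7S)-2,7-dimethyl-6-oxobicyclo[3.1.1]hept-2-ene-7-carbaldehyde
Conditions: Dess–Martin periodinane, CH2Cl2, 0 °C to rt
Reagents that add atoms: none
Why: Dess–Martin oxidation gives the non-enolisable neopentyl aldehyde under neutral conditions.

**Step 11**
Reactants: 13 keto aldehyde; 14 3-methylbut-3-en-2-one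
Product: 17 (1R,5S,7S)-7-[(1R)-1-hydroxy-4-methyl-3-oxopent-4-en-1-yl]-2,7-dimethylbicyclo[3.1.1]hept-2-en-6-one, via enol borinate 15 (not isolated), via boron aldolate 16 (not isolated)
Conditions: 14, (−)-Ipc2BCl, Et3N, Et2O, −78 to 0 °C; then 13, −78 to −20 °C; MeOH/pH 7 buffer work-up without H2O2
Reagents that add atoms: none
Why: Intermolecular Paterson boron aldol joins the two fragments at C2–C3 chemoselectively at the aldehyde (boron enolates ignore the ketone), and the Ipc ligands set (3R) by reagent control (expected about 5:1, minor C3 epimer removed by chromatography).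

**Step 12**
Reactants: 17 aldol
Product: 18 triethylsilyl ether of 17
Conditions: TESOTf, 2,6-lutidine, CH2Cl2, −78 °C
Reagents that add atoms: triethylsilyl triflate CC[Si](CC)(CC)OS(=O)(=O)C(F)(F)F
Why: Silylation blocks retro-aldol and alkoxide chemistry in the next step and can later be removed under mild acid.

**Step 13**
Reactants: 18 silylated keto enone
Product: 21 tricyclic ketol (T-C1 ketone, (3R)-OTES, C10-OH), via copper enolate 19 (not isolated), via copper aldolate 20 (not isolated)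
Conditions: [(Ph3P)CuH]6 (1.1 equiv Cu–H), toluene, −40 °C to rt; aq NH4Cl
Reagents that add atoms: none
Why: Stryker reductive aldol cyclisation: hydride adds to the terminal CH2 of the isopropenyl ketone to give only the C11 enolate, which closes the seven-membered ring onto the strained cyclobutanone from the only face the tether can reach, so C11 is anti and the C10 configuration is fixed.

**Step 14**
Reactants: 21 tricyclic ketol
Product: 22 C10 methyl oxalate of 21
Conditions: ClC(O)CO2Me, pyridine, DMAP (cat.), CH2Cl2, 0 °C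
Reagents that add atoms: methyl chlorooxoacetate COC(=O)C(Cl)=O
Why: The highly reactive oxalyl chloride acylates the tertiary cyclobutanol without an alkoxide, which avoids retro-aldol.

**Step 15**
Reactants: 22 oxalate
Product: 23 tricyclic ketone (T-C1 ketone, (3R)-OTES, C10-H)
Conditions: Bu3SnH, AIBN (cat.), toluene, 100 °C
Reagents that add atoms: none
Why: Radical deoxygenation of a tertiary methyl oxalate (Dolan–MacMillan type); the bridgehead C10 radical can only take hydrogen on its outer face, so the target C10 configuration results.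

**Step 16**
Reactants: 23 silyl ether
Product: 24 β-hydroxy ketone (T-C1 ketone, (3R)-OH)
Conditions: PPTS (cat.), MeOH, 0 °C to rt
Reagents that add atoms: none
Why: Mild acid methanolysis removes the TES group without affecting the acid-sensitive pinene-type alkene.

**Step 17**
Reactants: 24 β-hydroxy ketone
Product: 26 (1R)-hydroxy (3R)-acetate, via samarium hemiacetal 25 (not isolated)
Conditions: SmI2 (0.3 equiv), MeCHO (10 equiv), THF, −10 °C
Reagents that add atoms: acetaldehyde CC=O
Why: Evans–Tishchenko reduction delivers hydride intramolecularly from the C3 hemiacetal, which sets C1 trans (1,3-anti) to C3–O and leaves the two oxygens differentiated as acetate and free alcohol.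

**Step 18**
Reactants: 26 hydroxy acetate
Product: 27 (1R)-OTBS (3R)-acetate
Conditions: TBSOTf, 2,6-lutidine, CH2Cl2, 0 °C
Reagents that add atoms: tert-butyldimethylsilyl triflate CC(C)(C)[Si](C)(C)OS(=O)(=O)C(F)(F)F
Why: The silyl triflate protects the hindered neopentyl C1 alcohol under non-acylating conditions, so no acetyl migration occurs.

**Step 19**
Reactants: 27 protected diol
Product: 28 enone (T-C6 ketone conjugated to C7=C8)
Conditions: CrO3, 3,5-dimethylpyrazole, CH2Cl2, −20 °C
Reagents that add atoms: chromium trioxide O=[Cr](=O)=O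
Why: Cr(VI)–pyrazole allylic oxidation takes the ring CH2 of the α-pinene-type alkene to the verbenone-type enone, the same site selectivity as α-pinene to verbenone.

**Step 20**
Reactants: 28 enone acetate
Product: 29 (1R)-OTBS (3R)-hydroxy enone
Conditions: K2CO3, MeOH, rt
Reagents that add atoms: none
Why: Methanolysis removes the acetate; the enone has no epimerisable centre (C5 is a bridgehead) and a fully substituted β-carbon.

**Step 21**
Reactants: 29 C3 alcohol; 30 angelic acid
Product: 32 (3R)-angelate (1R)-OTBS enone, via mixed anhydride 31 (not isolated)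
Conditions: 30, 2,4,6-trichlorobenzoyl chloride, Et3N, toluene, rt; then 29, 75 °C
Reagents that add atoms: none
Why: Yamaguchi esterification without DMAP acylates the hindered alcohol at the angeloyl carbonyl and keeps the (Z)-geometry.

**Step 22**
Reactants: 32 silyl ether
Product: 33 (1R)-hydroxy (3R)-angelate enone
Conditions: HF·pyridine, pyridine, THF, 0 °C to rt
Reagents that add atoms: none
Why: Acidic fluoride desilylation avoids the basic conditions that could cause 1,3-acyl migration or angelate isomerisation.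

**Step 23**
Reactants: 33 C1 alcohol; 34 methacryloyl chloride
Product: 35 target CNP0317071.1
Conditions: 34, Et3N, DMAP (cat.), CH2Cl2, 0 °C to rt
Reagents that add atoms: none
Why: Acyl chloride esterification with nucleophilic catalysis installs the methacrylate on the last free hydroxyl.

**Compound list**
1 | geranyl acetate, (2E)-3,7-dimethylocta-2,6-dien-1-yl acetate | CC(C)=CCC/C(C)=C/COC(C)=O | starting material
2 | (2E,6E)-8-hydroxy-3,7-dimethylocta-2,6-dien-1-yl acetate | OC/C(C)=C/CC/C(C)=C/COC(C)=O | intermediate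
3 | (2E,6E)-8-(tert-butyldiphenylsilyloxy)-3,7-dimethylocta-2,6-dien-1-yl acetate | CC(C)(C)[Si](c1ccccc1)(c1ccccc1)OC/C(C)=C/CC/C(C)=C/COC(C)=O | intermediate
4 | (2E,6E)-8-(tert-butyldiphenylsilyloxy)-3,7-dimethylocta-2,6-dien-1-ol | CC(C)(C)[Si](c1ccccc1)(c1ccccc1)OC/C(C)=C/CC/C(C)=C/CO | intermediate
5 | (2E,6E)-8-(tert-butyldiphenylsilyloxy)-3,7-dimethylocta-2,6-dienal | CC(C)(C)[Si](c1ccccc1)(c1ccccc1)OC/C(C)=C/CC/C(C)=C/C=O | intermediate
6 | (2E,6E)-8-(tert-butyldiphenylsilyloxy)-3,7-dimethylocta-2,6-dienoic acid | CC(C)(C)[Si](c1ccccc1)(c1ccccc1)OC/C(C)=C/CC/C(C)=C/C(=O)O | intermediate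
7 | (2E,6E)-8-(tert-butyldiphenylsilyloxy)-3,7-dimethylocta-2,6-dienoyl chloride | CC(C)(C)[Si](c1ccccc1)(c1ccccc1)OC/C(C)=C/CC/C(C)=C/C(=O)Cl | intermediate (not isolated)
8 | vinylketene, (6E)-8-(tert-butyldiphenylsilyloxy)-7-methyl-3-methylideneocta-1,6-dien-1-one | CC(C)(C)[Si](c1ccccc1)(c1ccccc1)OC/C(C)=C/CCC(=C)C=C=O | intermediate (not isolated)
9 | rac-(1R*,5S*,7S*)-7-[(tert-butyldiphenylsilyloxy)methyl]-7-methyl-2-methylidenebicyclo[3.1.1]heptan-6-one (racemate, one enantiomer drawn; 7-methyl syn to the C2–C4 bridge) | CC(C)(C)[Si](c1ccccc1)(c1ccccc1)OC[C@@]2(C)[C@@H]3CCC(=C)[C@H]2C3=O | intermediate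
10 | rac-(1R*,5S*,7S*)-7-[(tert-butyldiphenylsilyloxy)methyl]-2,7-dimethylbicyclo[3.1.1]hept-2-en-6-one (racemate, one enantiomer drawn) | CC(C)(C)[Si](c1ccccc1)(c1ccccc1)OC[C@@]2(C)[C@@H]3CC=C(C)[C@H]2C3=O | intermediate
11 | (1R,5S,7S)-7-[(tert-butyldiphenylsilyloxy)methyl]-2,7-dimethylbicyclo[3.1.1]hept-2-en-6-one (single enantiomer) | CC(C)(C)[Si](c1ccccc1)(c1ccccc1)OC[C@@]2(C)[C@@H]3CC=C(C)[C@H]2C3=O | intermediate
12 | (1R,5S,7S)-7-(hydroxymethyl)-2,7-dimethylbicyclo[3.1.1]hept-2-en-6-one | OC[C@@]1(C)[C@@H]2CC=C(C)[C@H]1C2=O | intermediate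
13 | (1R,5S,7S)-2,7-dimethyl-6-oxobicyclo[3.1.1]hept-2-ene-7-carbaldehyde | O=C[C@@]1(C)[C@@H]2CC=C(C)[C@H]1C2=O | intermediate
14 | 3-methylbut-3-en-2-one (methyl isopropenyl ketone) | CC(=O)C(C)=C | starting material
15 | enol borinate, 2-[bis(isopinocampheyl)boryloxy]-3-methylbuta-1,3-diene (Ipc from (+)-α-pinene) | C=C(C)C(=C)OB([C@@H]1C[C@@H]2C[C@@H](C2(C)C)[C@H]1C)[C@@H]1C[C@@H]2C[C@@H](C2(C)C)[C@H]1C | intermediate (not isolated)
16 | boron aldolate, O-bis(isopinocampheyl)boryl derivative of 17 | C=C(C)C(=O)C[C@@H](OB([C@@H]1C[C@@H]2C[C@@H](C2(C)C)[C@H]1C)[C@@H]1C[C@@H]2C[C@@H](C2(C)C)[C@H]1C)[C@@]1(C)[C@@H]2CC=C(C)[C@H]1C2=O | intermediate (not isolated)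
17 | (1R,5S,7S)-7-[(1R)-1-hydroxy-4-methyl-3-oxopent-4-en-1-yl]-2,7-dimethylbicyclo[3.1.1]hept-2-en-6-one | C=C(C)C(=O)C[C@@H](O)[C@@]1(C)[C@@H]2CC=C(C)[C@H]1C2=O | intermediate
18 | (1R,5S,7S)-2,7-dimethyl-7-[(1R)-4-methyl-3-oxo-1-(triethylsilyloxy)pent-4-en-1-yl]bicyclo[3.1.1]hept-2-en-6-one | C=C(C)C(=O)C[C@@H](O[Si](CC)(CC)CC)[C@@]1(C)[C@@H]2CC=C(C)[C@H]1C2=O | intermediate
19 | copper(I) enolate of the 1,4-reduced enone (T-C11=C1–OCu; phosphine ligands omitted) | CC(C)=C(O[Cu])C[C@@H](O[Si](CC)(CC)CC)[C@@]1(C)[C@@H]2CC=C(C)[C@H]1C2=O | intermediate (not isolated)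
20 | copper(I) aldolate of 21 (T-C10–OCu) | O=C1C[C@@H](O[Si](CC)(CC)CC)[C@@]2(C)[C@@H]3CC=C(C)[C@H]2[C@]3(O[Cu])C1(C)C | intermediate (not isolated)
21 | tricyclic ketol: T-C1 ketone, (3R)-triethylsilyloxy, C10-hydroxy (syn to the C6–C8 bridge), C7=C8 alkene, ring-fusion centres as in the target | O=C1C[C@@H](O[Si](CC)(CC)CC)[C@@]2(C)[C@@H]3CC=C(C)[C@H]2[C@]3(O)C1(C)C | intermediate
22 | methyl oxalate of the C10 hydroxyl of 21 | O=C1C[C@@H](O[Si](CC)(CC)CC)[C@@]2(C)[C@@H]3CC=C(C)[C@H]2[C@]3(OC(=O)C(=O)OC)C1(C)C | intermediate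
23 | tricyclic ketone: T-C1 ketone, (3R)-triethylsilyloxy, C10-H | O=C1C[C@@H](O[Si](CC)(CC)CC)[C@@]2(C)[C@@H]3CC=C(C)[C@H]2[C@@H]3C1(C)C | intermediate
24 | tricyclic β-hydroxy ketone: T-C1 ketone, (3R)-hydroxy | O=C1C[C@@H](O)[C@@]2(C)[C@@H]3CC=C(C)[C@H]2[C@@H]3C1(C)C | intermediate
25 | samarium(III) hemiacetal alkoxide from 24 and acetaldehyde (on the C3 oxygen) | O=C1C[C@@H](OC(C)O[Sm](I)I)[C@@]2(C)[C@@H]3CC=C(C)[C@H]2[C@@H]3C1(C)C | intermediate (not isolated)
26 | tricyclic (1R)-hydroxy (3R)-acetate (1,3-trans) | O[C@@H]1C[C@@H](OC(C)=O)[C@@]2(C)[C@@H]3CC=C(C)[C@H]2[C@@H]3C1(C)C | intermediate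
27 | tricyclic (1R)-tert-butyldimethylsilyloxy (3R)-acetate | CC(C)(C)[Si](C)(C)O[C@@H]1C[C@@H](OC(C)=O)[C@@]2(C)[C@@H]3CC=C(C)[C@H]2[C@@H]3C1(C)C | intermediate
28 | tricyclic enone: T-C6 ketone, C7=C8, (1R)-OTBS, (3R)-acetate | CC(C)(C)[Si](C)(C)O[C@@H]1C[C@@H](OC(C)=O)[C@@]2(C)[C@@H]3C(=O)C=C(C)[C@H]2[C@@H]3C1(C)C | intermediate
29 | tricyclic enone: (1R)-OTBS, (3R)-hydroxy | CC(C)(C)[Si](C)(C)O[C@@H]1C[C@@H](O)[C@@]2(C)[C@@H]3C(=O)C=C(C)[C@H]2[C@@H]3C1(C)C | intermediate
30 | angelic acid, (Z)-2-methylbut-2-enoic acid | C/C=C(/C)C(=O)O | starting material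
31 | angelic 2,4,6-trichlorobenzoic anhydride | C/C=C(/C)C(=O)OC(=O)c1c(Cl)cc(Cl)cc1Cl | intermediate (not isolated)
32 | tricyclic enone: (1R)-OTBS, (3R)-angelate | CC(C)(C)[Si](C)(C)O[C@@H]1C[C@@H](OC(=O)/C(C)=C\C)[C@@]2(C)[C@@H]3C(=O)C=C(C)[C@H]2[C@@H]3C1(C)C | intermediate
33 | tricyclic enone: (1R)-hydroxy, (3R)-angelate | O[C@@H]1C[C@@H](OC(=O)/C(C)=C\C)[C@@]2(C)[C@@H]3C(=O)C=C(C)[C@H]2[C@@H]3C1(C)C | intermediate
34 | methacryloyl chloride | C=C(C)C(Cl)=O | starting material
35 | CNP0317071.1: tricyclic enone with (1R)-methacrylate and (3R)-angelate | C=C(C)C(=O)O[C@@H]1C[C@@H](OC(=O)/C(C)=C\C)[C@@]2(C)[C@@H]3C(=O)C=C(C)[C@H]2[C@@H]3C1(C)C | target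

**Totals**
Total step count: 23. Longest linear sequence: 23 steps (from geranyl acetate 1).

**Steps most likely to fail**

Step 6 (ketene [2+2]): the allylic silyl ether lowers the nucleophilicity of the alkene, so ketene oligomerisation may win. Fallback, setting out from acid 6 and returning at ketone 9: the acid chloride 7 is treated with dimethylamine to give the N,N-dimethylamide F1. Tf2O and 2,4,6-collidine in 1,2-dichloroethane at 80 °C convert it into the vinylketeniminium triflate F2, a much stronger electrophile than the ketene. Its intramolecular [2+2] gives the cyclobutaniminium triflate F3, and aqueous NaHCO3 hydrolysis returns 9 (with 10), which enter step 7.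

Step 13 (reductive aldol): the copper enolate may be quenched before it closes the congested seven-membered ring. Fallback, setting out from 18 and returning at 21: catalytic Stryker reagent with PhMe2SiH traps the conjugate-reduction product as the dimethylphenylsilyl enol ether F4. NBS in THF at −78 °C gives the tertiary α-bromo ketone F5. SmI2 in THF at −78 °C forms the samarium(III) enolate F6, which closes onto the cyclobutanone to the samarium aldolate F7 (intramolecular Reformatsky-type aldol); work-up gives 21.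

Step 15 (deoxygenation): fragmentation of the oxalate to the strained cyclobutyl radical may be slow. Fallback, setting out from 21 and returning at 23: NaBH4 in MeOH reduces the C1 ketone to the diol F8 (C1 configuration immaterial). Thiophosgene and DMAP close the cyclic thionocarbonate F9 over the C1 and C10 oxygens. Bu3SnH/AIBN cleaves it at the tertiary C10–O bond (stronger C=S to C=O driving force) to the stannyl thiolcarbonate F10. K2CO3/MeOH converts this to the C1 alcohol F11, and Dess–Martin oxidation gives 23.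

**Further compounds**
F1 | step 6 | (2E,6E)-8-(tert-butyldiphenylsilyloxy)-N,N,3,7-tetramethylocta-2,6-dienamide | CC(C)(C)[Si](c1ccccc1)(c1ccccc1)OC/C(C)=C/CC/C(C)=C/C(=O)N(C)C
F2 | step 6 | vinylketeniminium triflate from F1 | CC(C)(C)[Si](c1ccccc1)(c1ccccc1)OC/C(C)=C/CCC(=C)C=C=[N+](C)C.[O-]S(=O)(=O)C(F)(F)F
F3 | step 6 | racemic cyclobutaniminium triflate (N,N-dimethyliminium of 9) | CC(C)(C)[Si](c1ccccc1)(c1ccccc1)OC[C@@]2(C)[C@@H]3CCC(=C)[C@H]2C3=[N+](C)C.[O-]S(=O)(=O)C(F)(F)F
F4 | step 13 | dimethylphenylsilyl enol ether of the 1,4-reduced enone | CC(C)=C(O[Si](C)(C)c1ccccc1)C[C@@H](O[Si](CC)(CC)CC)[C@@]1(C)[C@@H]2CC=C(C)[C@H]1C2=O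
F5 | step 13 | tertiary α-bromo ketone | CC(C)(Br)C(=O)C[C@@H](O[Si](CC)(CC)CC)[C@@]1(C)[C@@H]2CC=C(C)[C@H]1C2=O
F6 | step 13 | samarium(III) enolate | CC(C)=C(O[Sm](I)I)C[C@@H](O[Si](CC)(CC)CC)[C@@]1(C)[C@@H]2CC=C(C)[C@H]1C2=O
F7 | step 13 | samarium(III) aldolate of 21 | O=C1C[C@@H](O[Si](CC)(CC)CC)[C@@]2(C)[C@@H]3CC=C(C)[C@H]2[C@]3(O[Sm](I)I)C1(C)C
F8 | step 15 | tricyclic 1,10-diol with (3R)-OTES (C1 epimer mixture) | OC1C[C@@H](O[Si](CC)(CC)CC)[C@@]2(C)[C@@H]3CC=C(C)[C@H]2[C@]3(O)C1(C)C
F9 | step 15 | cyclic thionocarbonate of F8 | S=C1OC2C[C@@H](O[Si](CC)(CC)CC)[C@@]3(C)[C@@H]4CC=C(C)[C@H]3[C@]4(O1)C2(C)C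
F10 | step 15 | C1 O-(tributylstannylthio)carbonyl derivative with C10-H | CCCC[Sn](CCCC)(CCCC)SC(=O)OC1C[C@@H](O[Si](CC)(CC)CC)[C@@]2(C)[C@@H]3CC=C(C)[C@H]2[C@@H]3C1(C)C
F11 | step 15 | tricyclic C1 alcohol with (3R)-OTES and C10-H | OC1C[C@@H](O[Si](CC)(CC)CC)[C@@]2(C)[C@@H]3CC=C(C)[C@H]2[C@@H]3C1(C)C
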